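One D cannot stand in G and in Z at once, so which of them leads is a question about one ratio, Z over G, and its common logarithm is positive when Z leads and negative when G leads.

| flask | D | E | remark | time |
|---|---|---|---|---|
| north | 11 mM | 30 mM | run made earlier |  |
| south-east | 11 mM | 51 mM | run made earlier |  |
| red | 11 mM | 22.0 mM |  | 5.0 d |
| ochre | 11 mM | 29.0 mM |  | 5.0 d |
| amber | 11 mM | 37.0 mM |  | 5.0 d |

- which of these there is most of at the end, counted by the D in it, red (X / G / Z / L)
- which of these there is most of at the end, counted by the D in it, ochre (X / G / Z / L)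
- which of these there is most of at the end, counted by the D in it, amber (X / G / Z / L)
- amount of the one of these that there is most of at the end, in percent of the D charged, red
- amount of the one of these that there is most of at the end, in percent of the D charged, ochre
- amount of the one of these that there is most of at the end, in percent of the D charged, amber

| run | time / d | L / % | Z / % | X / % | G / % | D / % |
|---|---|---|---|---|---|---|
| north | 0.625 | 0.3 | 8.8 | 8.0 | 58.5 | 23.9 |
| north | 1.67 | 2.1 | 26.4 | 9.3 | 56.7 | 3.9 |
| north | 3.00 | 4.6 | 40.1 | 8.6 | 46.5 | 0.4 |
| north | 5.00 | 6.9 | 50.8 | 6.9 | 37.1 | 0.1 |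
| south-east | 0.625 | 0 | 21.2 | 4.5 | 62.4 | 9.8 |
| south-east | 1.67 | 1.4 | 49.8 | 4.3 | 42.1 | 1.1 |
| south-east | 3.00 | 3.1 | 66.2 | 4.4 | 26.7 | 0.2 |
| south-east | 5.00 | 5.2 | 74.7 | 2.4 | 17.9 | 0 |

(standard deviation of a reading: 0.5 percentage points)

- percentages count the D that a species holds: one J counts as two
- L is meant together with its J
- reactions considered so far: E + X -> L; E + G <-> Z; E -> Q; D + E -> G; D -> X; D + L <-> J
- in an amount of L, one J counts as one L

Both earlier runs were read at 5.00 d, the time asked for, so their last rows go straight into a small table:

| run | charged [E] | Z | G | logarithm of Z/G |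
|---|---|---|---|---|
| north | 30 mM | 50.8% | 37.1% | 0.136 |
| south-east | 51 mM | 74.7% | 17.9% | 0.620 |

Reading down the columns, Z rises and G falls as charged [E] goes up, and both runs have Z ahead. Reading the last column against the second gives the decade width of E, the rise in charged [E] that lifts the logarithm of Z/G by one unit at this time and this charge of D: 43.4 mM.

Stepping from north by that width gives −0.0479 for red, 0.113 for ochre and 0.298 for amber. So this reckoning puts G ahead in red and Z ahead in ochre and amber. Red stands 8.00 mM below north, outside the span of the two runs, so its sign is an extrapolation of the line. There the line makes Z 0.896 of G.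

The forecast names G at 47% (43% to 51%) for red, Z at 49% (46% to 51.5%) for ochre and Z at 61% (58% to 65%) for amber. Its ground is this: “Each Z costs two E”. The leaders match the line's; in red the forecast has Z near 35 percent beside G near 47 percent, amounts that the line, which gives a ratio, does not give.

The flasks give G at 46.8% in red, Z at 48.9% in ochre and Z at 61.0% in amber.

    E + X → L (k = 0.353 M⁻¹ h⁻¹)
    E + G ⇌ Z (K = 159 M⁻¹, k = 0.679 M⁻¹ h⁻¹)
    E → Q (k = 2.80 × 10⁻⁵ h⁻¹)
    D + E → G (k = 3.33 M⁻¹ h⁻¹)
    D → X (k = 0.0116 h⁻¹)
    D + L ⇌ J, settled at all times (K = 130 M⁻¹)

In red, D, the limiting reagent, stands at 0.294% at 5.00 d, with E at 38.5% of its own charge. Red's logarithm is −0.125 against the reckoned −0.0479, and red and amber together give a width of 33.2 mM against 43.4 mM. Taken from the 3.00 d rows, the width is 45.8 mM, which carries north to −0.239 for red read at 3.0 d. That flask holds Z at 26.8% and G at 53.9%, a logarithm of −0.303.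

The earlier runs and the new flask come from a simulation for an exercise; scatter was added.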